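**Overview**

- Numbering: chain C1 (acid) to C10 (alkylidene carbon of ring B); ring C is the dioxane (C3–C6). Cuts: C8–C9 (alkyl–alkenyl Suzuki); in ring B the C9–B and C10–CH2 bonds across an alkyne; in ring C the C3–O and C6–O bonds back to H2O2; then C2–C3 (crotylation) and C6–C7/C8–O (two methylene transfers).
- Forward: ring A is bought and ring B closes on it in the copper step. Separately an oxetane is built and exchanged for ring C. The halves are joined at C8–C9 and C1 is oxidised last.
- Stereochemistry: C2 and C3 come from a reagent-controlled syn crotylation, C6 from a catalyst-controlled methylene transfer. C3 and C6 are each inverted once when H2O2 is stitched in. The Z alkene comes from syn borylcupration.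
- Enabling feature: C10 lies one CH2 from one carbon and two CH2 from the other carbon of the tetrasubstituted ring A/ring B fusion alkene, with C8 cis to the one-CH2 arm. Ring B with its Z alkene is therefore the syn adduct of boron and an allylic CH2 across a butynyl alkyne held cis on ring A.

Key step: step 7

Remark: the LaLi3(binaphthoxide)3 catalyst made from (S)-binaphthol is assumed to deliver the first methylene to the Re face of the methyl ketone (S epoxide); if a trial on 22 shows the opposite sense, the (R)-binaphthol complex is used.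

**Ring A/ring B half (fragment 1)**

Step 1
Reactants: 1 2,2-dimethylcyclohexan-1-one; 2 dimethyl carbonate
Product: 3 methyl 3,3-dimethyl-2-oxocyclohexane-1-carboxylate
Conditions: NaH, (MeO)2CO, THF, reflux; aq. HCl
Reagents that add atoms: none
Why: Claisen-type C-methoxycarbonylation of the sodium enolate, which can only form on the CH2 side of the ketone; the new stereocentre is not controlled and is erased in step 2.

Step 2
Reactants: 3 methyl 3,3-dimethyl-2-oxocyclohexane-1-carboxylate
Product: 4 methyl 3,3-dimethyl-2-(trifluoromethanesulfonyloxy)cyclohex-1-ene-1-carboxylate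
Conditions: NaH, Et2O, 0 °C; Tf2O
Reagents that add atoms: triflic anhydride, O=S(=O)(OS(=O)(=O)C(F)(F)F)C(F)(F)F
Why: Enol triflate formation by O-sulfonylation of the chelated sodium enolate of the β-keto ester, which fixes the ring alkene between the ester carbon and the carbon next to the gem-dimethyl group.

Step 3
Reactants: 4 methyl 3,3-dimethyl-2-(trifluoromethanesulfonyloxy)cyclohex-1-ene-1-carboxylate; 5 (4-bromobut-1-yn-1-yl)trimethylsilane
Product: 7 methyl 3,3-dimethyl-2-[4-(trimethylsilyl)but-3-yn-1-yl]cyclohex-1-ene-1-carboxylate, via alkylzinc bromide 6 (not isolated)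
Conditions: 5, Zn (BrCH2CH2Br, Me3SiCl), LiCl, THF, 50 °C; then 4, Pd(dppf)Cl2 (5 mol %), THF, 60 °C
Reagents that add atoms: none
Why: Negishi coupling in which LiCl-assisted zinc insertion gives the primary alkylzinc 6, which transmetalates to the alkenylpalladium formed by oxidative addition of zerovalent palladium into the ester-activated enol triflate, the wide bite angle of dppf favouring reductive elimination over β-hydride elimination.

Step 4
Reactants: 7 methyl 3,3-dimethyl-2-[4-(trimethylsilyl)but-3-yn-1-yl]cyclohex-1-ene-1-carboxylate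
Product: 8 {3,3-dimethyl-2-[4-(trimethylsilyl)but-3-yn-1-yl]cyclohex-1-en-1-yl}methanol
Conditions: i-Bu2AlH (2.5 equiv), CH2Cl2, −78 → 0 °C; aq. KNaC4H4O6
Reagents that add atoms: none
Why: Hydride reduction of the tetrasubstituted enoate (1,2-reduction of an ester) to the primary allylic alcohol, the silyl alkyne being inert at this temperature.

Step 5
Reactants: 8 {3,3-dimethyl-2-[4-(trimethylsilyl)but-3-yn-1-yl]cyclohex-1-en-1-yl}methanol
Product: 9 [2-(but-3-yn-1-yl)-3,3-dimethylcyclohex-1-en-1-yl]methanol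
Conditions: K2CO3 (cat.), MeOH, rt
Reagents that add atoms: none
Why: Base-catalysed protodesilylation in which methoxide attacks silicon and methanol protonates the acetylide, freeing the terminal alkyne.

Step 6
Reactants: 9 [2-(but-3-yn-1-yl)-3,3-dimethylcyclohex-1-en-1-yl]methanol
Product: 10 [2-(but-3-yn-1-yl)-3,3-dimethylcyclohex-1-en-1-yl]methyl diethyl phosphate
Conditions: ClP(O)(OEt)2, pyridine, DMAP (cat.), CH2Cl2, 0 °C
Reagents that add atoms: diethyl chlorophosphate, CCOP(=O)(Cl)OCC
Why: O-Phosphorylation of the primary allylic alcohol through the N-phosphorylpyridinium species, the ionisable product being passed through base-washed silica and used at once.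

Step 7
Reactants: 10 [2-(but-3-yn-1-yl)-3,3-dimethylcyclohex-1-en-1-yl]methyl diethyl phosphate
Product: 12 2-{(Z)-[5,5-dimethyl-3,4,5,6,7,8-hexahydronaphthalen-2(1H)-ylidene]methyl}-4,4,5,5-tetramethyl-1,3,2-dioxaborolane, via alkenylcopper 11 (not isolated)
Conditions: CuCl (10 mol %), Xantphos (10 mol %), KOtBu (1.2 equiv), B2pin2 (1.2 equiv), THF, 30 °C, no proton source
Reagents that add atoms: bis(pinacolato)diboron, CC1(C)OB(OC1(C)C)B1OC(C)(C)C(C)(C)O1
Why: Proposed new method: KOtBu turns CuCl/Xantphos into a tert-butoxide of monovalent copper that is borylated by B2pin2; the borylcopper adds syn across the terminal alkyne with boron on the CH terminus (C9) and copper on C10 to give 11, whose C–Cu bond then displaces the phosphate at the primary allylic carbon while KOtBu regenerates the alkoxide. The closest known reaction types are the copper-catalysed three-component boryl-allylation of alkynes with allylic phosphates and the copper-catalysed intramolecular alkylboration of alkynes that carry a tethered alkyl halide; their merger on an alkyne-tethered allylic phosphate has not been shown. Ring B, the only ring formed, closes by 6-exo-tet substitution at the primary allylic CH2. No stereocentre is created; the Z geometry of C9=C10 is controlled by the syn borylcupration and by retention at C10 in the C–C bond formation, which leave boron cis to the new bond to the doubly allylic CH2. The step needs boron at the alkyne terminus, alkyne insertion ahead of direct borylation of the phosphate, and substitution at the primary rather than the fully substituted allylic terminus. These are secured by the steric bias of the bulky bisphosphine borylcopper on a terminal alkyne, by the gem-dimethyl-flanked tetrasubstituted γ-carbon that slows direct allylic borylation, and by the fact that γ-attack would need a cyclobutane with adjacent quaternary carbons, while the cis placement of both arms on the ring A alkene and the absence of a proton source let the alkenylcopper cyclise before it is quenched.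

Step 8
Reactants: 12 2-{(Z)-[5,5-dimethyl-3,4,5,6,7,8-hexahydronaphthalen-2(1H)-ylidene]methyl}-4,4,5,5-tetramethyl-1,3,2-dioxaborolane
Product: 13 {(Z)-[5,5-dimethyl-3,4,5,6,7,8-hexahydronaphthalen-2(1H)-ylidene]methyl}boronic acid
Conditions: NaIO4, NH4OAc, acetone/H2O, rt
Reagents that add atoms: water, O
Why: Oxidative cleavage of the pinacol ester, in which periodate destroys the pinacol released by the hydrolysis equilibrium (glycol cleavage) and the untouched C–B bond keeps the Z geometry.

**Dioxane half (fragment 2)**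

Step 9
Reactants: 14 6-methylhept-5-en-2-one
Product: 16 4-oxopentanal, via ozonide 15 (not isolated)
Conditions: O3, CH2Cl2, −78 °C; Me2S, −78 °C → rt
Reagents that add atoms: ozone, [O-][O+]=O
Why: Ozonolysis, in which cycloaddition of ozone to the trisubstituted alkene and recombination give ozonide 15, which Me2S reduces to the keto aldehyde and acetone.

Step 10
Reactants: 16 4-oxopentanal; 17 (Z)-but-2-ene
Product: 21 (5R,6R)-5-hydroxy-6-methyloct-7-en-2-one, via (Z)-crotylpotassium 18 (not isolated), via (Z)-crotylborane 19 (not isolated), via borinate 20 (not isolated)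
Conditions: 17 (2 equiv), n-BuLi, KOtBu, THF, −78 → −45 °C; (−)-Ipc2BOMe, −78 °C; BF3·OEt2; 16, −78 °C; NaOH, H2O2, 0 °C → rt
Reagents that add atoms: none
Why: Brown asymmetric crotylboration, in which the Z-crotylborane reacts through a closed chair (Zimmerman–Traxler) transition state to give the syn pair, the isopinocampheyl groups derived from (+)-α-pinene direct attack to the Si face of the aldehyde (5R,6R), and the aldehyde reacts at −78 °C in preference to the methyl ketone.

Step 11
Reactants: 21 (5R,6R)-5-hydroxy-6-methyloct-7-en-2-one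
Product: 22 (5R,6R)-5-[(tert-butyldimethylsilyl)oxy]-6-methyloct-7-en-2-one
Conditions: TBSCl, imidazole, DMF, rt
Reagents that add atoms: tert-butyldimethylsilyl chloride, CC(C)(C)[Si](C)(C)Cl
Why: Silyl ether formation at the secondary alcohol through the N-silylimidazolium species, leaving the ketone untouched.

Step 12
Reactants: 22 (5R,6R)-5-[(tert-butyldimethylsilyl)oxy]-6-methyloct-7-en-2-one; 23 trimethylsulfoxonium iodide
Product: 26 tert-butyldimethyl({(3R,4R)-3-methyl-6-[(2S)-2-methyloxetan-2-yl]hex-1-en-4-yl}oxy)silane, via sulfoxonium methylide 24 (not isolated), via epoxide 25 (not isolated)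
Conditions: 23, NaH, THF, 65 °C (gives 24); 22, LaLi3[(S)-binaphthoxide]3 (5 mol %), (2,4,6-(MeO)3C6H2)3P=O (5 mol %), 5 Å MS, THF, rt; then more 24 and catalyst (to 20 mol %), 45 °C
Reagents that add atoms: none
Why: Corey–Chaykovsky epoxidation followed by ring expansion of the epoxide by a second ylide (attack at the epoxide CH2, then 4-exo-tet closure), the lanthanum–lithium binaphthoxide directing the first methylene to the Re face of the methyl ketone to set C6 (S), which the ring expansion does not touch.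

Step 13
Reactants: 26 tert-butyldimethyl({(3R,4R)-3-methyl-6-[(2S)-2-methyloxetan-2-yl]hex-1-en-4-yl}oxy)silane
Product: 27 (3R,4R)-3-methyl-6-[(2S)-2-methyloxetan-2-yl]hex-1-en-4-ol
Conditions: Bu4NF, THF, 0 °C → rt
Reagents that add atoms: none
Why: Fluoride-induced desilylation driven by the Si–F bond, the oxetane being stable to fluoride.

Step 14
Reactants: 27 (3R,4R)-3-methyl-6-[(2S)-2-methyloxetan-2-yl]hex-1-en-4-ol
Product: 28 (3R,4R)-3-methyl-6-[(2S)-2-methyloxetan-2-yl]hex-1-en-4-yl methanesulfonate
Conditions: MsCl, Et3N, CH2Cl2, 0 °C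
Reagents that add atoms: methanesulfonyl chloride, CS(=O)(=O)Cl
Why: Mesylate formation at the secondary alcohol with retention at C3, the oxetane being inert to the amine base.

Step 15
Reactants: 28 (3R,4R)-3-methyl-6-[(2S)-2-methyloxetan-2-yl]hex-1-en-4-yl methanesulfonate
Product: 29 (3R,4R,7R)-7-hydroperoxy-9-hydroxy-3,7-dimethylnon-1-en-4-yl methanesulfonate
Conditions: H2O2 (anhydrous, in Et2O, excess), Me3SiOTf (cat.), Et2O, −78 → −20 °C
Reagents that add atoms: hydrogen peroxide, OO
Why: Lewis acid-activated perhydrolysis of a 2,2-disubstituted oxetane, in which H2O2 attacks the quaternary ring carbon C6 from the face opposite the departing oxygen and so inverts C6, while the mesylate and the vinyl group are inert to cold acid.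

Step 16
Reactants: 29 (3R,4R,7R)-7-hydroperoxy-9-hydroxy-3,7-dimethylnon-1-en-4-yl methanesulfonate
Product: 30 2-{(3R,6S)-6-[(2R)-but-3-en-2-yl]-3-methyl-1,2-dioxan-3-yl}ethan-1-ol
Conditions: KOtBu (1.0 equiv), 18-crown-6, toluene, 0 °C, high dilution
Reagents that add atoms: none
Why: Intramolecular alkylation of the hydroperoxide, in which the peroxy anion (far more acidic than the primary alcohol, so the only anion formed) displaces the C3 mesylate by 6-exo-tet SN2 with inversion to close ring C.

Step 17
Reactants: 30 2-{(3R,6S)-6-[(2R)-but-3-en-2-yl]-3-methyl-1,2-dioxan-3-yl}ethan-1-ol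
Product: 32 (3R,6S)-3-(2-bromoethyl)-6-[(2R)-but-3-en-2-yl]-3-methyl-1,2-dioxane, via mesylate 31 (not isolated)
Conditions: MsCl, Et3N, THF, 0 °C; then LiBr, rt
Reagents that add atoms: lithium bromide, [Li+].[Br-]
Why: Mesylation followed by Finkelstein-type SN2 displacement by bromide at an unhindered primary carbon, phosphine-based brominations being avoided because phosphines reduce the O–O bond.

Step 18
Reactants: 32 (3R,6S)-3-(2-bromoethyl)-6-[(2R)-but-3-en-2-yl]-3-methyl-1,2-dioxane
Product: 35 (2R)-2-[(3S,6R)-6-(2-bromoethyl)-6-methyl-1,2-dioxan-3-yl]propan-1-ol, via ozonide 33 (not isolated), via aldehyde 34 (not isolated)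
Conditions: O3, CH2Cl2, −78 °C; then NaBH4, MeOH, −78 → 0 °C
Reagents that add atoms: ozone, [O-][O+]=O
Why: Ozonolysis with reductive work-up, in which ozone cleaves the only alkene to ozonide 33 and NaBH4, which does not reduce dialkyl peroxides, takes it through aldehyde 34 to the primary alcohol at low temperature before C2 can epimerise.

Step 19
Reactants: 35 (2R)-2-[(3S,6R)-6-(2-bromoethyl)-6-methyl-1,2-dioxan-3-yl]propan-1-ol
Product: 36 {(2R)-2-[(3S,6R)-6-(2-bromoethyl)-6-methyl-1,2-dioxan-3-yl]propoxy}(tert-butyl)dimethylsilane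
Conditions: TBSCl, imidazole, CH2Cl2, rt
Reagents that add atoms: tert-butyldimethylsilyl chloride, CC(C)(C)[Si](C)(C)Cl
Why: Silyl ether formation at the primary alcohol, which keeps C1 at the alcohol level so that no carbonyl-activated C2–H can trigger β-elimination of the peroxide in the basic coupling.

**Union and end game**

Step 20
Reactants: 13 {(Z)-[5,5-dimethyl-3,4,5,6,7,8-hexahydronaphthalen-2(1H)-ylidene]methyl}boronic acid; 36 {(2R)-2-[(3S,6R)-6-(2-bromoethyl)-6-methyl-1,2-dioxan-3-yl]propoxy}(tert-butyl)dimethylsilane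
Product: 37 tert-butyl{(2R)-2-[(3S,6S)-6-[(Z)-3-(5,5-dimethyl-3,4,5,6,7,8-hexahydronaphthalen-2(1H)-ylidene)propyl]-6-methyl-1,2-dioxan-3-yl]propoxy}dimethylsilane
Conditions: 13 (1.5 equiv), Pd(OAc)2 (5 mol %), [HP(t-Bu)2Me]BF4 (10 mol %), KOtBu (3 equiv), t-amyl alcohol, rt
Reagents that add atoms: none
Why: Suzuki–Miyaura coupling of an unactivated primary alkyl bromide, in which the electron-rich trialkylphosphine lets zerovalent palladium insert into the C–Br bond at room temperature, reductive elimination outruns β-hydride elimination, and the alkenyl group is transferred with retention of the Z geometry (the C6 descriptor changes from R to S through the CIP ranking only).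

Step 21
Reactants: 37 tert-butyl{(2R)-2-[(3S,6S)-6-[(Z)-3-(5,5-dimethyl-3,4,5,6,7,8-hexahydronaphthalen-2(1H)-ylidene)propyl]-6-methyl-1,2-dioxan-3-yl]propoxy}dimethylsilane
Product: 38 (2R)-2-[(3S,6S)-6-[(Z)-3-(5,5-dimethyl-3,4,5,6,7,8-hexahydronaphthalen-2(1H)-ylidene)propyl]-6-methyl-1,2-dioxan-3-yl]propan-1-ol
Conditions: HF·pyridine, pyridine, THF, 0 °C → rt
Reagents that add atoms: none
Why: Desilylation of a primary silyl ether with buffered HF·pyridine, mild enough for the peroxide and the acid-sensitive skipped diene.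

Step 22
Reactants: 38 (2R)-2-[(3S,6S)-6-[(Z)-3-(5,5-dimethyl-3,4,5,6,7,8-hexahydronaphthalen-2(1H)-ylidene)propyl]-6-methyl-1,2-dioxan-3-yl]propan-1-ol
Product: 39 (2S)-2-[(3S,6S)-6-[(Z)-3-(5,5-dimethyl-3,4,5,6,7,8-hexahydronaphthalen-2(1H)-ylidene)propyl]-6-methyl-1,2-dioxan-3-yl]propanal
Conditions: Dess–Martin periodinane, NaHCO3, CH2Cl2, 0 °C; used at once
Reagents that add atoms: none
Why: Dess–Martin oxidation, in which ligand exchange at hypervalent iodine and internal deprotonation give the aldehyde under buffered, non-basic conditions, so that C2 should not epimerise and the β-peroxide should not be eliminated.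

Step 23
Reactants: 39 (2S)-2-[(3S,6S)-6-[(Z)-3-(5,5-dimethyl-3,4,5,6,7,8-hexahydronaphthalen-2(1H)-ylidene)propyl]-6-methyl-1,2-dioxan-3-yl]propanal
Product: 40 (2S)-2-[(3S,6S)-6-[(Z)-3-(5,5-dimethyl-3,4,5,6,7,8-hexahydronaphthalen-2(1H)-ylidene)propyl]-6-methyl-1,2-dioxan-3-yl]propanoic acid (CNP0223199.2)
Conditions: NaClO2, NaH2PO4, 2-methyl-2-butene (large excess), t-BuOH/H2O, 0 °C
Reagents that add atoms: sodium chlorite, [Na+].[O-]Cl=O
Why: Pinnick oxidation, in which chlorous acid adds to the aldehyde and fragments to the acid and HOCl, the excess 2-methyl-2-butene trapping HOCl before it can attack the two electron-rich alkenes and the weakly acidic buffer preserving C2.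

**Compound list**

1 | 2,2-dimethylcyclohexan-1-one | CC1(C)CCCCC1=O | starting material
2 | dimethyl carbonate | COC(=O)OC | starting material
3 | methyl 3,3-dimethyl-2-oxocyclohexane-1-carboxylate (racemic) | COC(=O)C1CCCC(C)(C)C1=O | intermediate
4 | methyl 3,3-dimethyl-2-(trifluoromethanesulfonyloxy)cyclohex-1-ene-1-carboxylate | COC(=O)C1=C(OS(=O)(=O)C(F)(F)F)C(C)(C)CCC1 | intermediate
5 | (4-bromobut-1-yn-1-yl)trimethylsilane | C[Si](C)(C)C#CCCBr | starting material
6 | bromo[4-(trimethylsilyl)but-3-yn-1-yl]zinc | C[Si](C)(C)C#CCC[Zn]Br | intermediate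
7 | methyl 3,3-dimethyl-2-[4-(trimethylsilyl)but-3-yn-1-yl]cyclohex-1-ene-1-carboxylate | COC(=O)C1=C(CCC#C[Si](C)(C)C)C(C)(C)CCC1 | intermediate
8 | {3,3-dimethyl-2-[4-(trimethylsilyl)but-3-yn-1-yl]cyclohex-1-en-1-yl}methanol | OCC1=C(CCC#C[Si](C)(C)C)C(C)(C)CCC1 | intermediate
9 | [2-(but-3-yn-1-yl)-3,3-dimethylcyclohex-1-en-1-yl]methanol | OCC1=C(CCC#C)C(C)(C)CCC1 | intermediate
10 | [2-(but-3-yn-1-yl)-3,3-dimethylcyclohex-1-en-1-yl]methyl diethyl phosphate | C#CCCC1=C(COP(=O)(OCC)OCC)CCCC1(C)C | intermediate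
11 | (Z)-β-boryl alkenylcopper from 10: copper on the internal, pinacolboryl on the terminal alkene carbon, cis to each other (Xantphos on copper not drawn) | CCOP(=O)(OCC)OCC1=C(CC/C([Cu])=C/B2OC(C)(C)C(C)(C)O2)C(C)(C)CCC1 | intermediate
12 | 2-{(Z)-[5,5-dimethyl-3,4,5,6,7,8-hexahydronaphthalen-2(1H)-ylidene]methyl}-4,4,5,5-tetramethyl-1,3,2-dioxaborolane | CC1(C)OB(/C=C2/CCC3=C(CCCC3(C)C)C2)OC1(C)C | intermediate
13 | {(Z)-[5,5-dimethyl-3,4,5,6,7,8-hexahydronaphthalen-2(1H)-ylidene]methyl}boronic acid | OB(O)/C=C1/CCC2=C(CCCC2(C)C)C1 | intermediate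
14 | 6-methylhept-5-en-2-one | CC(C)=CCCC(C)=O | starting material
15 | 4-(5,5-dimethyl-1,2,4-trioxolan-3-yl)butan-2-one (ozonide) | CC(=O)CCC1OOC(C)(C)O1 | intermediate
16 | 4-oxopentanal | CC(=O)CCC=O | intermediate
17 | (Z)-but-2-ene | C/C=C\C | starting material
18 | (Z)-but-2-en-1-ylpotassium | C/C=C\C[K] | intermediate
19 | (Z)-but-2-en-1-yl-diisopinocampheylborane, isopinocampheyl groups from (+)-α-pinene | C/C=C\CB([C@@H]1C[C@@H]2C[C@H]([C@H]1C)C2(C)C)[C@@H]1C[C@@H]2C[C@H]([C@H]1C)C2(C)C | intermediate
20 | (5R,6R)-6-methyl-2-oxooct-7-en-5-yl diisopinocampheylborinate | C[C@H](C=C)[C@H](OB([C@@H]1C[C@@H]2C[C@H]([C@H]1C)C2(C)C)[C@@H]1C[C@@H]2C[C@H]([C@H]1C)C2(C)C)CCC(C)=O | intermediate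
21 | (5R,6R)-5-hydroxy-6-methyloct-7-en-2-one | C[C@H](C=C)[C@H](O)CCC(C)=O | intermediate
22 | (5R,6R)-5-[(tert-butyldimethylsilyl)oxy]-6-methyloct-7-en-2-one | C[C@H](C=C)[C@H](O[Si](C)(C)C(C)(C)C)CCC(C)=O | intermediate
23 | trimethylsulfoxonium iodide | C[S+](C)(C)=O.[I-] | starting material
24 | dimethylsulfoxonium methylide | C[S+](C)(=O)[CH2-] | intermediate
25 | tert-butyldimethyl({(3R,4R)-3-methyl-6-[(2S)-2-methyloxiran-2-yl]hex-1-en-4-yl}oxy)silane | C[C@H](C=C)[C@H](O[Si](C)(C)C(C)(C)C)CC[C@@]1(C)CO1 | intermediate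
26 | tert-butyldimethyl({(3R,4R)-3-methyl-6-[(2S)-2-methyloxetan-2-yl]hex-1-en-4-yl}oxy)silane | C[C@H](C=C)[C@H](O[Si](C)(C)C(C)(C)C)CC[C@@]1(C)CCO1 | intermediate
27 | (3R,4R)-3-methyl-6-[(2S)-2-methyloxetan-2-yl]hex-1-en-4-ol | C[C@H](C=C)[C@H](O)CC[C@@]1(C)CCO1 | intermediate
28 | (3R,4R)-3-methyl-6-[(2S)-2-methyloxetan-2-yl]hex-1-en-4-yl methanesulfonate | C[C@H](C=C)[C@H](OS(C)(=O)=O)CC[C@@]1(C)CCO1 | intermediate
29 | (3R,4R,7R)-7-hydroperoxy-9-hydroxy-3,7-dimethylnon-1-en-4-yl methanesulfonate | C[C@H](C=C)[C@H](OS(C)(=O)=O)CC[C@](C)(CCO)OO | intermediate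
30 | 2-{(3R,6S)-6-[(2R)-but-3-en-2-yl]-3-methyl-1,2-dioxan-3-yl}ethan-1-ol | C[C@H](C=C)[C@@H]1CC[C@](C)(CCO)OO1 | intermediate
31 | 2-{(3R,6S)-6-[(2R)-but-3-en-2-yl]-3-methyl-1,2-dioxan-3-yl}ethyl methanesulfonate | C[C@H](C=C)[C@@H]1CC[C@](C)(CCOS(C)(=O)=O)OO1 | intermediate
32 | (3R,6S)-3-(2-bromoethyl)-6-[(2R)-but-3-en-2-yl]-3-methyl-1,2-dioxane | C[C@H](C=C)[C@@H]1CC[C@](C)(CCBr)OO1 | intermediate
33 | 1,2,4-trioxolane (ozonide) of the vinyl group of 32, mixture at the new acetal carbon | C[C@H](C1OCOO1)[C@@H]1CC[C@](C)(CCBr)OO1 | intermediate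
34 | (2S)-2-[(3S,6R)-6-(2-bromoethyl)-6-methyl-1,2-dioxan-3-yl]propanal | C[C@H](C=O)[C@@H]1CC[C@](C)(CCBr)OO1 | intermediate
35 | (2R)-2-[(3S,6R)-6-(2-bromoethyl)-6-methyl-1,2-dioxan-3-yl]propan-1-ol | C[C@H](CO)[C@@H]1CC[C@](C)(CCBr)OO1 | intermediate
36 | {(2R)-2-[(3S,6R)-6-(2-bromoethyl)-6-methyl-1,2-dioxan-3-yl]propoxy}(tert-butyl)dimethylsilane | C[C@H](CO[Si](C)(C)C(C)(C)C)[C@@H]1CC[C@](C)(CCBr)OO1 | intermediate
37 | tert-butyl{(2R)-2-[(3S,6S)-6-[(Z)-3-(5,5-dimethyl-3,4,5,6,7,8-hexahydronaphthalen-2(1H)-ylidene)propyl]-6-methyl-1,2-dioxan-3-yl]propoxy}dimethylsilane | C[C@H](CO[Si](C)(C)C(C)(C)C)[C@@H]1CC[C@](C)(CC/C=C2/CCC3=C(CCCC3(C)C)C2)OO1 | intermediate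
38 | (2R)-2-[(3S,6S)-6-[(Z)-3-(5,5-dimethyl-3,4,5,6,7,8-hexahydronaphthalen-2(1H)-ylidene)propyl]-6-methyl-1,2-dioxan-3-yl]propan-1-ol | C[C@H](CO)[C@@H]1CC[C@](C)(CC/C=C2/CCC3=C(CCCC3(C)C)C2)OO1 | intermediate
39 | (2S)-2-[(3S,6S)-6-[(Z)-3-(5,5-dimethyl-3,4,5,6,7,8-hexahydronaphthalen-2(1H)-ylidene)propyl]-6-methyl-1,2-dioxan-3-yl]propanal | C[C@H](C=O)[C@@H]1CC[C@](C)(CC/C=C2/CCC3=C(CCCC3(C)C)C2)OO1 | intermediate
40 | (2S)-2-[(3S,6S)-6-[(Z)-3-(5,5-dimethyl-3,4,5,6,7,8-hexahydronaphthalen-2(1H)-ylidene)propyl]-6-methyl-1,2-dioxan-3-yl]propanoic acid | C[C@H](C(=O)O)[C@@H]1CC[C@](C)(CC/C=C2/CCC3=C(CCCC3(C)C)C2)OO1 | target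

**Step count**

Total: 23 steps. Longest linear sequence: 15 steps (steps 9–19, then 20–23, from 6-methylhept-5-en-2-one). The ring A/ring B branch is 8 steps before the union.

**The three steps most likely to fail**

1. Step 7 (the proposed new method). The borylcopper may substitute or borylate the allylic phosphate before it adds to the alkyne, the terminal alkyne may be deprotonated to an unreactive copper acetylide, or the alkenylcopper may be protonated before it closes the ring. The fallback sets out from enynol 9 and comes back at boronate 12, making the two bonds one after the other with known reactions. Pd(PPh3)4-catalysed cis-silylstannation of the terminal alkyne with Me3SiSnMe3 (THF, 65 °C), which puts tin on the internal and silicon on the terminal carbon, would give {2-[(3Z)-4-(trimethylsilyl)-3-(trimethylstannyl)but-3-en-1-yl]-3,3-dimethylcyclohex-1-en-1-yl}methanol F1. MsCl, LiCl and 2,4,6-collidine in DMF would convert it into the allylic chloride {(1Z)-4-[2-(chloromethyl)-6,6-dimethylcyclohex-1-en-1-yl]-1-(trimethylsilyl)but-1-en-2-yl}trimethylstannane F2. MeLi in THF at −78 °C would exchange tin for lithium with retention to the β-silyl alkenyllithium F3 (lithium cis to silicon, not isolated), which would close ring B by intramolecular alkylation at the primary allylic chloride to {(Z)-[5,5-dimethyl-3,4,5,6,7,8-hexahydronaphthalen-2(1H)-ylidene]methyl}trimethylsilane F4. Iododesilylation with N-iodosuccinimide in (CF3)2CHOH at 0 °C (retention) would give (2Z)-2-(iodomethylidene)-5,5-dimethyl-1,2,3,4,5,6,7,8-octahydronaphthalene F5. Miyaura borylation (B2pin2, PdCl2(PPh3)2, PPh3, KOPh, toluene, 50 °C) would then return the route to 12.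

2. Step 16. E2 loss of the mesylate toward the conjugated diene, or slow substitution at the β-branched secondary carbon, may outrun the 6-exo-tet ring closure. The fallback sets out from keto aldehyde 16 and comes back at bromide 32; it closes ring C at the aldehyde oxidation level and makes the C2–C3 bond afterwards. Selective acetalisation of the aldehyde (HC(OMe)3, CeCl3·7H2O, MeOH) would give 5,5-dimethoxypentan-2-one F6. The double methylene transfer of step 12 would give (2S)-2-(3,3-dimethoxypropyl)-2-methyloxetane F7. Ethereal H2O2 with Me3SiOTf would open the oxetane with inversion to (3R)-3-hydroperoxy-6,6-dimethoxy-3-methylhexan-1-ol F8 (not isolated), which under the same acid should close by peroxyacetal exchange to 2-[(3R)-6-methoxy-3-methyl-1,2-dioxan-3-yl]ethan-1-ol F9. MsCl/Et3N then LiBr would give (3R)-3-(2-bromoethyl)-6-methoxy-3-methyl-1,2-dioxane F10. SnCl4 with (E)-but-2-en-1-yltrimethylsilane at −78 °C would ionise the peroxyacetal to a peroxycarbenium ion, which the allylsilane should capture at its γ-carbon. This addition is known for 3-alkoxy-1,2-dioxanes but is not expected to control C2 and C3, so 32 would have to be separated from its C2 and C3 isomers before the route continues at step 18.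

3. Step 20. The electron-rich trialkylphosphine and zerovalent palladium may reduce the O–O bond, the alkylpalladium may undergo β-hydride elimination faster than it couples, or KOtBu may fragment the peroxide. The fallback sets out from boronic acid 13 and bromide 36 and comes back at 37; it reverses the polarity so that palladium inserts into an alkenyl iodide with a triarylarsine ligand at room temperature. N-Iodosuccinimide in MeCN (ipso-iododeboronation with retention) would convert 13 into the alkenyl iodide F5 described above. KOtBu in THF at 0 °C would dehydrobrominate 36 to tert-butyl{(2R)-2-[(3S,6R)-6-ethenyl-6-methyl-1,2-dioxan-3-yl]propoxy}dimethylsilane F11. 9-BBN would hydroborate the vinyl group at its terminal carbon to tert-butyl{(2R)-2-[(3S,6S)-6-[2-(9-borabicyclo[3.3.1]nonan-9-yl)ethyl]-6-methyl-1,2-dioxan-3-yl]propoxy}dimethylsilane F12 (not isolated). B-alkyl Suzuki–Miyaura coupling of F12 with F5 (Pd(dppf)Cl2, AsPh3, Cs2CO3, DMF/THF/H2O, rt) would give 37.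

**Further compounds**

F1 | step 7 | {2-[(3Z)-4-(trimethylsilyl)-3-(trimethylstannyl)but-3-en-1-yl]-3,3-dimethylcyclohex-1-en-1-yl}methanol | OCC1=C(CC/C(=C/[Si](C)(C)C)[Sn](C)(C)C)C(C)(C)CCC1
F2 | step 7 | {(1Z)-4-[2-(chloromethyl)-6,6-dimethylcyclohex-1-en-1-yl]-1-(trimethylsilyl)but-1-en-2-yl}trimethylstannane | ClCC1=C(CC/C(=C/[Si](C)(C)C)[Sn](C)(C)C)C(C)(C)CCC1
F3 | step 7 | β-silyl alkenyllithium from F2, lithium cis to silicon | ClCC1=C(CC/C([Li])=C/[Si](C)(C)C)C(C)(C)CCC1
F4 | step 7 | {(Z)-[5,5-dimethyl-3,4,5,6,7,8-hexahydronaphthalen-2(1H)-ylidene]methyl}trimethylsilane | C[Si](C)(C)/C=C1/CCC2=C(CCCC2(C)C)C1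
F5 | step 7 | (2Z)-2-(iodomethylidene)-5,5-dimethyl-1,2,3,4,5,6,7,8-octahydronaphthalene | I/C=C1/CCC2=C(CCCC2(C)C)C1
F6 | step 16 | 5,5-dimethoxypentan-2-one | COC(OC)CCC(C)=O
F7 | step 16 | (2S)-2-(3,3-dimethoxypropyl)-2-methyloxetane | COC(OC)CC[C@@]1(C)CCO1
F8 | step 16 | (3R)-3-hydroperoxy-6,6-dimethoxy-3-methylhexan-1-ol | COC(OC)CC[C@](C)(CCO)OO
F9 | step 16 | 2-[(3R)-6-methoxy-3-methyl-1,2-dioxan-3-yl]ethan-1-ol (mixture at the acetal carbon) | COC1CC[C@](C)(CCO)OO1
F10 | step 16 | (3R)-3-(2-bromoethyl)-6-methoxy-3-methyl-1,2-dioxane (mixture at the acetal carbon) | COC1CC[C@](C)(CCBr)OO1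
F11 | step 20 | tert-butyl{(2R)-2-[(3S,6R)-6-ethenyl-6-methyl-1,2-dioxan-3-yl]propoxy}dimethylsilane | C[C@H](CO[Si](C)(C)C(C)(C)C)[C@@H]1CC[C@](C)(C=C)OO1
F12 | step 20 | tert-butyl{(2R)-2-[(3S,6S)-6-[2-(9-borabicyclo[3.3.1]nonan-9-yl)ethyl]-6-methyl-1,2-dioxan-3-yl]propoxy}dimethylsilane | C[C@H](CO[Si](C)(C)C(C)(C)C)[C@@H]1CC[C@](C)(CCB2C3CCCC2CCC3)OO1
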